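**Retrosynthetic overview**

1. Target 15 comes from the tris(benzyl ether) 14 by hydrogenolysis; 14 comes from the 5,7-difluoroflavone 12 by exchange of both C–F bonds for C–OBn (SNAr).
2. 12 is cut into the B-ring methyl ketone 8 and 2,4,6-trifluorobenzoyl chloride 9: C3–C4 by enolate C-acylation, O1–C8a by intramolecular SNAr. The pyranone (ring C) is the only ring built; rings A and B enter as arenes.
3. 8 comes from 1,2,4-trimethoxybenzene 1: oxygen at C3 by lithiation between two methoxy groups and borylation–oxidation, acetyl by Friedel–Crafts acylation of the phenol acetate para to a methoxy group, then acetate exchanged for benzyl.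
4. Feature used: ring A carries its three oxygens at C5, C7 and C8a (O1), each ortho or para to C4a, the carbon that bears the C4 carbonyl. A symmetric 2,4,6-trifluorobenzoyl unit can therefore supply all three C–O bonds by addition–elimination, the first of them closing ring C.

Key step: step 6

Remark: the target has no stereogenic element, so the single-enantiomer requirement is met trivially and no step needs stereocontrol.

**Route**

Step 1
Reactants: 1 1,2,4-trimethoxybenzene
Product: 4 2,3,6-trimethoxyphenol, via aryllithium 2 (not isolated), via arylboronate 3 (not isolated)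
Conditions: n-BuLi, THF, 0 °C → rt; B(OMe)3, −78 °C → rt; AcOH, 30% aq. H2O2, 0 °C → rt
Reagents that add atoms: hydrogen peroxide, OO (phenol oxygen of 4); n-butyllithium, [Li]CCCC (lithium of 2 only); trimethyl borate, COB(OC)OC (boron and methoxy groups of 3 only)
Why: Directed ortho-metalation removes the C3 proton, the only one flanked by two methoxy groups, and borylation followed by peroxide oxidation replaces the C–Li bond by C–OH at the same carbon.

Step 2
Reactants: 4 2,3,6-trimethoxyphenol
Product: 5 2,3,6-trimethoxyphenyl acetate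
Conditions: Ac2O, pyridine, DMAP (cat.), CH2Cl2, 0 °C → rt
Reagents that add atoms: acetic anhydride, CC(=O)OC(C)=O
Why: DMAP-catalysed O-acylation of the hindered phenol turns the strongest donor of the ring into a weak one, so that it no longer directs the following electrophilic substitution.

Step 3
Reactants: 5 2,3,6-trimethoxyphenyl acetate
Product: 6 5-acetyl-2,3,6-trimethoxyphenyl acetate
Conditions: AcCl, SnCl4, CH2Cl2, −10 → 0 °C
Reagents that add atoms: acetyl chloride, CC(Cl)=O
Why: Friedel–Crafts acylation should enter at C5, which is ortho to one methoxy group and para to another, rather than at C4, which is para only to the weakly donating acetoxy group; the mild Lewis acid at low temperature limits ether cleavage and Fries migration.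

Step 4
Reactants: 6 5-acetyl-2,3,6-trimethoxyphenyl acetate
Product: 7 1-(3-hydroxy-2,4,5-trimethoxyphenyl)ethan-1-one
Conditions: K2CO3 (cat.), MeOH, rt
Reagents that add atoms: none
Why: Base-catalysed transesterification (methanolysis) of an aryl acetate is much faster than any reaction of the aryl ketone or the methyl ethers.

Step 5
Reactants: 7 1-(3-hydroxy-2,4,5-trimethoxyphenyl)ethan-1-one
Product: 8 1-[3-(benzyloxy)-2,4,5-trimethoxyphenyl]ethan-1-one
Conditions: BnBr, K2CO3, DMF, 50 °C
Reagents that add atoms: benzyl bromide, BrCc1ccccc1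
Why: Williamson ether synthesis on the phenoxide; the benzyl ether tolerates the strong bases of steps 6 and 7 and is removed together with the other benzyl groups in step 8.

Step 6
Reactants: 8 1-[3-(benzyloxy)-2,4,5-trimethoxyphenyl]ethan-1-one; 9 2,4,6-trifluorobenzoyl chloride
Product: 12 2-[3-(benzyloxy)-2,4,5-trimethoxyphenyl]-5,7-difluoro-4H-chromen-4-one, via lithium enolate 10 (not isolated), via 1,3-diketone 11 (not isolated)
Conditions: LiHMDS (2.2 equiv), THF, −78 °C; 9 (1.0 equiv), −78 → 0 °C; then DMF, 70 °C
Reagents that add atoms: lithium bis(trimethylsilyl)amide, [Li]N([Si](C)(C)C)[Si](C)(C)C (lithium of 10 only)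
Why: LiHMDS converts 8 into the lithium enolate 10, which attacks the acid chloride 9 through carbon (Claisen-type C-acylation, forming C3–C4) to give diketone 11, and the second equivalent of base removes 11 at once as its chelated lithium enolate. On warming in DMF the enolate oxygen of 11 adds to one of the two equivalent ortho C–F carbons and the Meisenheimer adduct expels fluoride (intramolecular SNAr by addition–elimination, forming O1–C8a). The closest established reaction type is the one-pot acylation and SNAr cyclisation of ketone enolates with 2-fluorobenzoyl chlorides to flavones. The pyranone closes as a six-membered ring by attack of the enolate oxygen on the arene carbon (6-exo-trig with respect to the C8–C8a bond); the ortho ketone and the two remaining fluorines make that carbon electrophilic enough, and formation of lithium fluoride makes the closure irreversible. No stereocentre is created. The step needs C- over O-acylation, which the lithium counter-ion, the low temperature and the excess base should secure, while the closure needs no regiocontrol because the trifluorophenyl ring is symmetric and attack through carbon would give a four-membered ring.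

Step 7
Reactants: 12 2-[3-(benzyloxy)-2,4,5-trimethoxyphenyl]-5,7-difluoro-4H-chromen-4-one
Product: 14 5,7-bis(benzyloxy)-2-[3-(benzyloxy)-2,4,5-trimethoxyphenyl]-4H-chromen-4-one, via 7-benzyloxy-5-fluoroflavone 13 (not isolated)
Conditions: BnOH (4 equiv), NaH (4 equiv), THF, 0 °C; then 12, THF–DMF, 0 → 50 °C
Reagents that add atoms: benzyl alcohol, OCc1ccccc1
Why: Intermolecular SNAr (addition–elimination) at C7 (para to C4a) and C5 (ortho to C4a), both activated by the C4 carbonyl, with the para fluoride expected to leave first and excess alkoxide with gentle heating completing the second exchange; alkoxide addition at C2 is reversible and returns the flavone.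

Step 8
Reactants: 14 5,7-bis(benzyloxy)-2-[3-(benzyloxy)-2,4,5-trimethoxyphenyl]-4H-chromen-4-one
Product: 15 5,7-dihydroxy-2-(3-hydroxy-2,4,5-trimethoxyphenyl)-4H-chromen-4-one (5,7,3'-trihydroxy-2',4',5'-trimethoxyflavone)
Conditions: H2 (1 atm), 10% Pd/C, THF–MeOH, rt
Reagents that add atoms: none
Why: Catalytic hydrogenolysis cleaves the three benzylic C–O bonds at ambient pressure, conditions under which the flavone C2=C3 bond, the carbonyl and the aryl methyl ethers are normally left intact.

**Compound list**

1 | 1,2,4-trimethoxybenzene | COc1ccc(OC)c(OC)c1 | starting material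
2 | (2,3,6-trimethoxyphenyl)lithium | [Li]c1c(OC)ccc(OC)c1OC | intermediate (not isolated)
3 | dimethyl (2,3,6-trimethoxyphenyl)boronate | COB(OC)c1c(OC)ccc(OC)c1OC | intermediate (not isolated)
4 | 2,3,6-trimethoxyphenol | COc1ccc(OC)c(O)c1OC | intermediate
5 | 2,3,6-trimethoxyphenyl acetate | COc1ccc(OC)c(OC(C)=O)c1OC | intermediate
6 | 5-acetyl-2,3,6-trimethoxyphenyl acetate | CC(=O)Oc1c(OC)c(OC)cc(C(C)=O)c1OC | intermediate
7 | 1-(3-hydroxy-2,4,5-trimethoxyphenyl)ethan-1-one | CC(=O)c1cc(OC)c(OC)c(O)c1OC | intermediate
8 | 1-[3-(benzyloxy)-2,4,5-trimethoxyphenyl]ethan-1-one | CC(=O)c1cc(OC)c(OC)c(OCc2ccccc2)c1OC | intermediate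
9 | 2,4,6-trifluorobenzoyl chloride | O=C(Cl)c1c(F)cc(F)cc1F | starting material
10 | lithium 1-[3-(benzyloxy)-2,4,5-trimethoxyphenyl]ethen-1-olate | [Li]OC(=C)c1cc(OC)c(OC)c(OCc2ccccc2)c1OC | intermediate (not isolated)
11 | 1-[3-(benzyloxy)-2,4,5-trimethoxyphenyl]-3-(2,4,6-trifluorophenyl)propane-1,3-dione | COc1cc(C(=O)CC(=O)c2c(F)cc(F)cc2F)c(OC)c(OCc2ccccc2)c1OC | intermediate (not isolated)
12 | 2-[3-(benzyloxy)-2,4,5-trimethoxyphenyl]-5,7-difluoro-4H-chromen-4-one | COc1cc(-c2cc(=O)c3c(F)cc(F)cc3o2)c(OC)c(OCc2ccccc2)c1OC | intermediate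
13 | 7-(benzyloxy)-2-[3-(benzyloxy)-2,4,5-trimethoxyphenyl]-5-fluoro-4H-chromen-4-one | COc1cc(-c2cc(=O)c3c(F)cc(OCc4ccccc4)cc3o2)c(OC)c(OCc2ccccc2)c1OC | intermediate (not isolated)
14 | 5,7-bis(benzyloxy)-2-[3-(benzyloxy)-2,4,5-trimethoxyphenyl]-4H-chromen-4-one | COc1cc(-c2cc(=O)c3c(OCc4ccccc4)cc(OCc4ccccc4)cc3o2)c(OC)c(OCc2ccccc2)c1OC | intermediate
15 | 5,7-dihydroxy-2-(3-hydroxy-2,4,5-trimethoxyphenyl)-4H-chromen-4-one | COc1cc(-c2cc(=O)c3c(O)cc(O)cc3o2)c(OC)c(O)c1OC | target

**Step count**

Total: 8 steps. Longest linear sequence: 8 steps (1 → 15); 9 enters at step 6.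

**Steps most likely to fail**

Step 6 (key step). The enolate may be acylated on oxygen, the diketonate may be acylated a second time, or the lithium-chelated diketonate may close too slowly. The fallback sets out from 8 and comes back at 12, forming C3–C4 by an aldol addition, which can only occur through carbon. The enolate 10 (LDA, THF, −78 °C) is added to 2,4,6-trifluorobenzaldehyde to give racemic 1-[3-(benzyloxy)-2,4,5-trimethoxyphenyl]-3-hydroxy-3-(2,4,6-trifluorophenyl)propan-1-one F1. Oxidation with Dess–Martin periodinane (CH2Cl2, rt) should give diketone 11, now isolated, and K2CO3 in DMF at 80 °C should close it to 12.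

Step 7. The exchange may stop after the first fluoride, because the new alkoxy group weakens the activation by the carbonyl, or alkoxide may add at C2 and open or cleave the pyranone. The fallback sets out from 9 and comes back at 14, moving the fluorine–oxygen exchange ahead of ring formation. Acid chloride 9 and t-BuOK (THF, 0 °C) give tert-butyl 2,4,6-trifluorobenzoate F2. Potassium benzyloxide (2 equiv, DMF) should displace the para fluoride first, next to the bulky ester, and then one of the two equivalent ortho fluorides, giving tert-butyl 2,4-bis(benzyloxy)-6-fluorobenzoate F3. TFA in CH2Cl2 at 0 °C frees 2,4-bis(benzyloxy)-6-fluorobenzoic acid F4, and oxalyl chloride with catalytic DMF gives 2,4-bis(benzyloxy)-6-fluorobenzoyl chloride F5. Reaction of F5 with ketone 8 under the conditions of step 6, with stronger heating for the closure, should pass through 1-[2,4-bis(benzyloxy)-6-fluorophenyl]-3-[3-(benzyloxy)-2,4,5-trimethoxyphenyl]propane-1,3-dione F6 and close on the one remaining ortho C–F bond to give 14 directly.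

Step 3. Acylation may occur in part at C4, the Lewis acid may cleave the methyl ether next to the new ketone, or the acetate may migrate in a Fries-type process. The fallback sets out from 1 and comes back at 7, placing the acetyl group first, where its position is not in doubt, and the oxygen afterwards. Friedel–Crafts acetylation of 1 (AcCl, SnCl4, CH2Cl2, 0 °C) gives 1-(2,4,5-trimethoxyphenyl)ethan-1-one F7, which is protected as 2-methyl-2-(2,4,5-trimethoxyphenyl)-1,3-dioxolane F8 (ethylene glycol, TsOH cat., toluene, Dean–Stark). Lithiation with n-BuLi in THF at 0 °C should again take place between the two methoxy groups to give [2,3,6-trimethoxy-5-(2-methyl-1,3-dioxolan-2-yl)phenyl]lithium F9. Trimethyl borate converts it into dimethyl [2,3,6-trimethoxy-5-(2-methyl-1,3-dioxolan-2-yl)phenyl]boronate F10, and hydrogen peroxide gives 2,3,6-trimethoxy-5-(2-methyl-1,3-dioxolan-2-yl)phenol F11. Dilute HCl in THF removes the ketal and gives 7.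

**Further compounds**

F1 | step 6 | 1-[3-(benzyloxy)-2,4,5-trimethoxyphenyl]-3-hydroxy-3-(2,4,6-trifluorophenyl)propan-1-one (racemic) | COc1cc(C(=O)CC(O)c2c(F)cc(F)cc2F)c(OC)c(OCc2ccccc2)c1OC
F2 | step 7 | tert-butyl 2,4,6-trifluorobenzoate | CC(C)(C)OC(=O)c1c(F)cc(F)cc1F
F3 | step 7 | tert-butyl 2,4-bis(benzyloxy)-6-fluorobenzoate | CC(C)(C)OC(=O)c1c(F)cc(OCc2ccccc2)cc1OCc1ccccc1
F4 | step 7 | 2,4-bis(benzyloxy)-6-fluorobenzoic acid | OC(=O)c1c(F)cc(OCc2ccccc2)cc1OCc1ccccc1
F5 | step 7 | 2,4-bis(benzyloxy)-6-fluorobenzoyl chloride | O=C(Cl)c1c(F)cc(OCc2ccccc2)cc1OCc1ccccc1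
F6 | step 7 | 1-[2,4-bis(benzyloxy)-6-fluorophenyl]-3-[3-(benzyloxy)-2,4,5-trimethoxyphenyl]propane-1,3-dione | COc1cc(C(=O)CC(=O)c2c(F)cc(OCc3ccccc3)cc2OCc2ccccc2)c(OC)c(OCc2ccccc2)c1OC
F7 | step 3 | 1-(2,4,5-trimethoxyphenyl)ethan-1-one | CC(=O)c1cc(OC)c(OC)cc1OC
F8 | step 3 | 2-methyl-2-(2,4,5-trimethoxyphenyl)-1,3-dioxolane | CC1(OCCO1)c1cc(OC)c(OC)cc1OC
F9 | step 3 | [2,3,6-trimethoxy-5-(2-methyl-1,3-dioxolan-2-yl)phenyl]lithium | CC1(OCCO1)c1cc(OC)c(OC)c([Li])c1OC
F10 | step 3 | dimethyl [2,3,6-trimethoxy-5-(2-methyl-1,3-dioxolan-2-yl)phenyl]boronate | CC1(OCCO1)c1cc(OC)c(OC)c(B(OC)OC)c1OC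
F11 | step 3 | 2,3,6-trimethoxy-5-(2-methyl-1,3-dioxolan-2-yl)phenol | CC1(OCCO1)c1cc(OC)c(OC)c(O)c1OC
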